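**Plan**

1. Retrosynthesis: the 3-methylbut-2-enoate C–O bond and the two phenol protecting groups are cut first. The furan is then opened at O1–C2, which leads back to an aryl alkyne (C2, C3) attached to a 2,2-disubstituted oxirane (C4, C5, O1).
2. The oxirane is cut at C4–C5 (ynone plus sulfonium methylide), the ynone at C3–C4 (arylacetylide plus Weinreb amide), and the side chain at C2'–C3' (methyl (S)-glycidate plus 2-methylprop-1-enyl Grignard reagent).
3. Forward: the aryl alkyne is made from 2,5-dihydroxybenzaldehyde and the chain from the glycidate. The two are joined as an ynone, C5 is added, the furan (the only ring formed) closes under gold catalysis, and desilylation, esterification and acetal removal finish the route.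
4. Enabling feature: the furan has the aryl group on C2 and the chain on C4, with hydrogen on C3 and C5. An oxygen shift from C4 to C2 in the alkynyl oxirane gives exactly this pattern and no other.
5. Stereochemistry: the only stereocentre, C1' (S), is C2 of methyl (S)-glycidate. None of the four bonds at this carbon is made or broken anywhere in the route.

Key step: step 8

Assumption: methyl (S)-glycidate, a commercial compound, is chosen over an O-protected glycidol because it already has the carbonyl carbon of the ynone at the right oxidation level, which saves a protecting-group exchange and two oxidations.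
Numbering used: furan O1, C2 (aryl), C3, C4 (chain), C5; side chain C1' (stereocentre) to C4'. Reagents whose atoms do not reach the target (MOMCl, TBSCl, N,O-dimethylhydroxylamine) are not numbered and are given with their SMILES in the step that uses them.

**Route**

Step 1
Reactants: 1 2,5-dihydroxybenzaldehyde
Product: 2 2,5-bis(methoxymethoxy)benzaldehyde
Conditions: MOMCl, iPr2NEt, CH2Cl2, 0 °C to rt
Reagents that add atoms: chloromethyl methyl ether, COCCl
Why: O-alkylation of both phenols with the reactive α-chloro ether (Williamson type) should give acetals that withstand the organolithium, ylide, fluoride and gold steps and can be removed at the end without Brønsted acid.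

Step 2
Reactants: 2 2,5-bis(methoxymethoxy)benzaldehyde; 3 dimethyl (1-diazo-2-oxopropyl)phosphonate
Product: 4 2-ethynyl-1,4-bis(methoxymethoxy)benzene
Conditions: K2CO3, MeOH, rt
Reagents that add atoms: dimethyl (1-diazo-2-oxopropyl)phosphonate (3), COP(=O)(OC)C(=[N+]=[N-])C(C)=O
Why: Ohira–Bestmann variant of the Seyferth–Gilbert homologation, in which methanolysis frees the diazomethylphosphonate anion, this adds to the aldehyde, and loss of phosphate and dinitrogen followed by a 1,2-hydrogen shift gives the terminal alkyne under conditions that do not harm the acetals.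

Step 3
Reactants: 5 methyl (S)-glycidate [methyl (2S)-oxirane-2-carboxylate]; 6 2-methylprop-1-enylmagnesium bromide
Product: 7 methyl (2S)-2-hydroxy-5-methylhex-4-enoate
Conditions: CuBr·SMe2 (10 mol %), THF, −78 to −40 °C; aq. NH4Cl
Reagents that add atoms: 2-methylprop-1-enylmagnesium bromide (6), CC(C)=C[Mg]Br
Why: Copper-catalysed Grignard opening of a terminal epoxide, in which the alkenylcuprate attacks the unsubstituted C3 by SN2 faster than the ester is attacked at this temperature, and since C2 takes no part its (S) configuration is carried over unchanged.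

Step 4
Reactants: 7 methyl (2S)-2-hydroxy-5-methylhex-4-enoate
Product: 8 methyl (2S)-2-[(tert-butyldimethylsilyl)oxy]-5-methylhex-4-enoate
Conditions: TBSCl, imidazole, DMF, rt
Reagents that add atoms: tert-butyldimethylsilyl chloride, CC(C)(C)[Si](C)(C)Cl
Why: Imidazole-promoted silylation of the secondary alcohol, a standard protection that leaves the α-centre untouched and masks the hydroxyl, which would otherwise add to the ynone made in step 6.

Step 5
Reactants: 8 methyl (2S)-2-[(tert-butyldimethylsilyl)oxy]-5-methylhex-4-enoate
Product: 9 (2S)-2-[(tert-butyldimethylsilyl)oxy]-N-methoxy-N,5-dimethylhex-4-enamide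
Conditions: MeNH(OMe)·HCl, iPrMgCl, THF, −20 to 0 °C
Reagents that add atoms: N,O-dimethylhydroxylamine hydrochloride, CNOC.Cl
Why: Weinreb amide formation by aminolysis of the methyl ester with the chloromagnesium amide made in the flask, which is fast at low temperature and is not expected to enolise the α-silyloxy ester.

Step 6
Reactants: 4 2-ethynyl-1,4-bis(methoxymethoxy)benzene; 9 (2S)-2-[(tert-butyldimethylsilyl)oxy]-N-methoxy-N,5-dimethylhex-4-enamide
Product: 12 (4S)-1-[2,5-bis(methoxymethoxy)phenyl]-4-[(tert-butyldimethylsilyl)oxy]-7-methyloct-6-en-1-yn-3-one, via lithium arylacetylide 10 (not isolated), via lithium hemiaminal adduct 11 (not isolated)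
Conditions: 4, n-BuLi, THF, −78 °C; then 9, −78 to 0 °C; aq. NH4Cl
Reagents that add atoms: none
Why: Weinreb ketone synthesis, in which the alkyne C–H is by far the most acidic site of 4, its lithium acetylide adds once to the amide, and the chelated tetrahedral adduct collapses to the ynone only on work-up, so that neither over-addition nor base-induced epimerisation of the ketone can occur in the flask.

Step 7
Reactants: 12 (4S)-1-[2,5-bis(methoxymethoxy)phenyl]-4-[(tert-butyldimethylsilyl)oxy]-7-methyloct-6-en-1-yn-3-one; 13 trimethylsulfonium iodide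
Product: 15 2-{[2,5-bis(methoxymethoxy)phenyl]ethynyl}-2-[(1S)-1-(tert-butyldimethylsilyloxy)-4-methylpent-3-enyl]oxirane (both epimers at the oxirane carbon), via sulfonium betaine 14 (not isolated)
Conditions: 13, n-BuLi, THF, −10 °C; then 12, −78 to 0 °C
Reagents that add atoms: trimethylsulfonium iodide (13), C[S+](C)C.[I-]
Why: Corey–Chaykovsky epoxidation, in which the unstabilised dimethylsulfonium methylide adds irreversibly to the carbonyl carbon of the ynone and the betaine closes by intramolecular displacement of dimethyl sulfide, the configuration of the new oxirane carbon being of no consequence because it becomes sp2 in step 8.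

Step 8
Reactants: 15 2-{[2,5-bis(methoxymethoxy)phenyl]ethynyl}-2-[(1S)-1-(tert-butyldimethylsilyloxy)-4-methylpent-3-enyl]oxirane
Product: 16 2-[2,5-bis(methoxymethoxy)phenyl]-4-[(1S)-1-(tert-butyldimethylsilyloxy)-4-methylpent-3-enyl]furan
Conditions: (Ph3P)AuNTf2 (3 mol %), CH2Cl2, 0 °C to rt
Reagents that add atoms: none
Why: The cationic monovalent gold complex binds the aryl alkyne, the strained C4–O bond of the oxirane opens toward the propargylic carbon C4 while the oxygen, still bonded to C5, adds to the gold-activated C2, and loss of the C5 proton followed by protodeauration at C3 gives the aromatic ring and returns the catalyst. The closest known reaction type is the gold-catalysed isomerisation of 2-alkynyl-2-alkyl oxiranes to 2,4-disubstituted furans. The furan, the only ring formed, closes at O1–C2 in a formal 5-endo-dig mode. No stereocentre is created: the oxirane carbon, used as both epimers, becomes sp2, and the (S) centre at C1' only stands next to the reacting carbon with none of its bonds involved. Regiochemistry needs no control because the connectivity of 15 places the aryl group on C2 and the chain on C4; what the step does need is chemoselectivity for the oxygen shift over attack of the trisubstituted alkene or of the ortho acetal oxygen on the same alkyne, and over a hydride shift from C1' or C5 to C4. Ring strain and the proximity of the oxirane oxygen should make the shift fast at 0 °C, where an internal aryl alkyne is a slow partner for enyne cyclisation and acetal transfer to an alkyne is not expected to proceed, and the non-basic, non-protic medium should leave the silyl ether and the acetals intact.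

Step 9
Reactants: 16 2-[2,5-bis(methoxymethoxy)phenyl]-4-[(1S)-1-(tert-butyldimethylsilyloxy)-4-methylpent-3-enyl]furan
Product: 17 (1S)-1-{5-[2,5-bis(methoxymethoxy)phenyl]furan-3-yl}-4-methylpent-3-en-1-ol
Conditions: TBAF, THF, 0 °C to rt; aq. NH4Cl
Reagents that add atoms: none
Why: Fluoride-induced desilylation, driven by the strong Si–F bond, cleaves only the O–Si bond, so the carbinol configuration is retained and the acetals, the furan and the alkene are untouched.

Step 10
Reactants: 17 (1S)-1-{5-[2,5-bis(methoxymethoxy)phenyl]furan-3-yl}-4-methylpent-3-en-1-ol; 18 3-methylbut-2-enoic acid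
Product: 19 (1S)-1-{5-[2,5-bis(methoxymethoxy)phenyl]furan-3-yl}-4-methylpent-3-enyl 3-methylbut-2-enoate
Conditions: DCC, DMAP (cat.), CH2Cl2, 0 °C to rt
Reagents that add atoms: 3-methylbut-2-enoic acid (18), CC(C)=CC(=O)O
Why: Steglich esterification, in which the carbodiimide-activated acid is passed by DMAP to the secondary hydroxyl with retention because the carbinol C–O bond is not broken, and the use of the free acid avoids the vinylketene pathway that deconjugates the corresponding acyl chloride under amine bases.

Step 11
Reactants: 19 (1S)-1-{5-[2,5-bis(methoxymethoxy)phenyl]furan-3-yl}-4-methylpent-3-enyl 3-methylbut-2-enoate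
Product: 21 (1S)-1-[5-(2,5-dihydroxyphenyl)furan-3-yl]-4-methylpent-3-enyl 3-methylbut-2-enoate, via bis(trimethylsilyl) ether 20 (not isolated)
Conditions: TMSOTf, 2,2'-bipyridyl, MeCN, 0 °C to rt, under argon; then H2O
Reagents that add atoms: none
Why: Silyl triflate–bipyridyl cleavage of aryl methoxymethyl ethers, in which the bipyridyl-buffered silyl triflate turns each aryl acetal into the aryl trimethylsilyl ether and water then hydrolyses it to the phenol, under non-protic and nearly neutral conditions that are expected to spare the furan-3-ylmethyl ester, the furan and the trisubstituted alkene.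

**Compound list**

1 | 2,5-dihydroxybenzaldehyde | O=Cc1cc(O)ccc1O | starting material
2 | 2,5-bis(methoxymethoxy)benzaldehyde | O=Cc1cc(OCOC)ccc1OCOC | intermediate
3 | dimethyl (1-diazo-2-oxopropyl)phosphonate | COP(=O)(OC)C(=[N+]=[N-])C(C)=O | starting material
4 | 2-ethynyl-1,4-bis(methoxymethoxy)benzene | C#Cc1cc(OCOC)ccc1OCOC | intermediate
5 | methyl (S)-glycidate [methyl (2S)-oxirane-2-carboxylate] | COC(=O)[C@@H]1CO1 | starting material
6 | 2-methylprop-1-enylmagnesium bromide | CC(C)=C[Mg]Br | starting material
7 | methyl (2S)-2-hydroxy-5-methylhex-4-enoate | CC(C)=CC[C@H](O)C(=O)OC | intermediate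
8 | methyl (2S)-2-[(tert-butyldimethylsilyl)oxy]-5-methylhex-4-enoate | CC(C)=CC[C@H](O[Si](C)(C)C(C)(C)C)C(=O)OC | intermediate
9 | (2S)-2-[(tert-butyldimethylsilyl)oxy]-N-methoxy-N,5-dimethylhex-4-enamide | CC(C)=CC[C@H](O[Si](C)(C)C(C)(C)C)C(=O)N(C)OC | intermediate
10 | lithium [2,5-bis(methoxymethoxy)phenyl]acetylide | [Li]C#Cc1cc(OCOC)ccc1OCOC | intermediate (not isolated)
11 | lithium (4S)-1-[2,5-bis(methoxymethoxy)phenyl]-4-[(tert-butyldimethylsilyl)oxy]-3-[methoxy(methyl)amino]-7-methyloct-6-en-1-yn-3-olate, both epimers at C3 | CC(C)=CC[C@H](O[Si](C)(C)C(C)(C)C)C(O[Li])(N(C)OC)C#Cc1cc(OCOC)ccc1OCOC | intermediate (not isolated)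
12 | (4S)-1-[2,5-bis(methoxymethoxy)phenyl]-4-[(tert-butyldimethylsilyl)oxy]-7-methyloct-6-en-1-yn-3-one | CC(C)=CC[C@H](O[Si](C)(C)C(C)(C)C)C(=O)C#Cc1cc(OCOC)ccc1OCOC | intermediate
13 | trimethylsulfonium iodide | C[S+](C)C.[I-] | starting material
14 | (4S)-1-[2,5-bis(methoxymethoxy)phenyl]-4-[(tert-butyldimethylsilyl)oxy]-3-[(dimethylsulfonio)methyl]-7-methyloct-6-en-1-yn-3-olate, both epimers at C3 | CC(C)=CC[C@H](O[Si](C)(C)C(C)(C)C)C([O-])(C[S+](C)C)C#Cc1cc(OCOC)ccc1OCOC | intermediate (not isolated)
15 | 2-{[2,5-bis(methoxymethoxy)phenyl]ethynyl}-2-[(1S)-1-(tert-butyldimethylsilyloxy)-4-methylpent-3-enyl]oxirane, both epimers at the oxirane carbon | CC(C)=CC[C@H](O[Si](C)(C)C(C)(C)C)C1(CO1)C#Cc1cc(OCOC)ccc1OCOC | intermediate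
16 | 2-[2,5-bis(methoxymethoxy)phenyl]-4-[(1S)-1-(tert-butyldimethylsilyloxy)-4-methylpent-3-enyl]furan | CC(C)=CC[C@H](O[Si](C)(C)C(C)(C)C)c1coc(-c2cc(OCOC)ccc2OCOC)c1 | intermediate
17 | (1S)-1-{5-[2,5-bis(methoxymethoxy)phenyl]furan-3-yl}-4-methylpent-3-en-1-ol | CC(C)=CC[C@H](O)c1coc(-c2cc(OCOC)ccc2OCOC)c1 | intermediate
18 | 3-methylbut-2-enoic acid | CC(C)=CC(=O)O | starting material
19 | (1S)-1-{5-[2,5-bis(methoxymethoxy)phenyl]furan-3-yl}-4-methylpent-3-enyl 3-methylbut-2-enoate | CC(C)=CC[C@H](OC(=O)C=C(C)C)c1coc(-c2cc(OCOC)ccc2OCOC)c1 | intermediate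
20 | (1S)-1-(5-{2,5-bis[(trimethylsilyl)oxy]phenyl}furan-3-yl)-4-methylpent-3-enyl 3-methylbut-2-enoate | CC(C)=CC[C@H](OC(=O)C=C(C)C)c1coc(-c2cc(O[Si](C)(C)C)ccc2O[Si](C)(C)C)c1 | intermediate (not isolated)
21 | (1S)-1-[5-(2,5-dihydroxyphenyl)furan-3-yl]-4-methylpent-3-enyl 3-methylbut-2-enoate | CC(C)=CC[C@H](OC(=O)C=C(C)C)c1coc(-c2cc(O)ccc2O)c1 | target

**Step count**

Total: 11 steps. Longest linear sequence: 9 steps (steps 3 to 11, from methyl (S)-glycidate 5); the aryl alkyne branch (steps 1 and 2) joins at step 6.

**Steps most likely to fail**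

Step 8. The gold-activated alkyne may be intercepted by the trisubstituted alkene five atoms away (enyne cycloisomerisation) or by the ortho acetal oxygen. Alternatively, positive charge building up at C4 may be quenched by a hydride shift from C1' or C5 instead of by ring closure, which would also erase the stereocentre. The fallback sets out from ynone 12 and forms the same O1–C2 bond from a diol, so that the tertiary C4–O bond is broken only in the aromatising dehydration. Addition of (isopropoxydimethylsilyl)methylmagnesium chloride to the ketone in THF at −78 °C should give the β-hydroxysilane (4S)-1-[2,5-bis(methoxymethoxy)phenyl]-4-[(tert-butyldimethylsilyl)oxy]-3-{[dimethyl(propan-2-yloxy)silyl]methyl}-7-methyloct-6-en-1-yn-3-ol F1. Tamao oxidation (H2O2, KF, KHCO3, THF/MeOH) should convert it into the 3-alkyne-1,2-diol (3S)-2-{[2,5-bis(methoxymethoxy)phenyl]ethynyl}-3-[(tert-butyldimethylsilyl)oxy]-6-methylhept-5-ene-1,2-diol F2. AgNO3 on silica gel in CH2Cl2 at rt should then bring about 5-endo-dig attack of the primary hydroxyl on the aryl-bearing alkyne carbon and loss of water, a known furan synthesis with monovalent silver, which has little tendency to trigger enyne cyclisation. The fallback comes back to the route at furan 16.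

Step 7. The basic ylide may remove the proton at the silyloxy-bearing carbon next to the ynone carbonyl, eroding the enantiopurity, or may add in conjugate fashion to the alkyne instead of to the carbonyl. The fallback sets out from Weinreb amide 9 and brings in C5 before the alkyne, so that no ynone is formed. Chloromethyllithium (ICH2Cl, MeLi·LiBr, THF, −78 °C) should give the chloromethyl ketone (3S)-3-[(tert-butyldimethylsilyl)oxy]-1-chloro-6-methylhept-5-en-2-one F3. The lithium acetylide 10, made less basic with anhydrous CeCl3, should add to the ketone to give the chlorohydrin (4S)-1-[2,5-bis(methoxymethoxy)phenyl]-4-[(tert-butyldimethylsilyl)oxy]-3-(chloromethyl)-7-methyloct-6-en-1-yn-3-ol F4. K2CO3 in MeOH should close F4 to the oxirane by intramolecular displacement of chloride. The fallback comes back to the route at oxirane 15.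

Step 11. The silyl triflate may ionise the furan-3-ylmethyl C–O bond of the ester, with loss of the acyloxy group or of configuration, and the electron-rich hydroquinone may be oxidised during work-up. The fallback sets out from furan 16 and removes the acetals while the carbinol still carries the silyl ether, the least ionisable group it can bear. TMSOTf and 2,2'-bipyridyl in MeCN followed by water should give 2-(4-{(1S)-1-[(tert-butyldimethylsilyl)oxy]-4-methylpent-3-enyl}furan-2-yl)benzene-1,4-diol F5. TBAF buffered with AcOH should give the triol 2-{4-[(1S)-1-hydroxy-4-methylpent-3-enyl]furan-2-yl}benzene-1,4-diol F6. Exhaustive acylation with acid 18, DCC and DMAP should give the tris-ester 2-{4-[(1S)-4-methyl-1-(3-methylbut-2-enoyloxy)pent-3-enyl]furan-2-yl}-1,4-phenylene bis(3-methylbut-2-enoate) F7. Pyrrolidine in CH2Cl2 at 0 °C should then cleave the two aryl esters selectively, since aryl esters undergo aminolysis far faster than the alkyl ester. The fallback comes back to the route at target 21.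

**Further compounds**

F1 | step 8 | (4S)-1-[2,5-bis(methoxymethoxy)phenyl]-4-[(tert-butyldimethylsilyl)oxy]-3-{[dimethyl(propan-2-yloxy)silyl]methyl}-7-methyloct-6-en-1-yn-3-ol | CC(C)=CC[C@H](O[Si](C)(C)C(C)(C)C)C(O)(C[Si](C)(C)OC(C)C)C#Cc1cc(OCOC)ccc1OCOC
F2 | step 8 | (3S)-2-{[2,5-bis(methoxymethoxy)phenyl]ethynyl}-3-[(tert-butyldimethylsilyl)oxy]-6-methylhept-5-ene-1,2-diol | CC(C)=CC[C@H](O[Si](C)(C)C(C)(C)C)C(O)(CO)C#Cc1cc(OCOC)ccc1OCOC
F3 | step 7 | (3S)-3-[(tert-butyldimethylsilyl)oxy]-1-chloro-6-methylhept-5-en-2-one | CC(C)=CC[C@H](O[Si](C)(C)C(C)(C)C)C(=O)CCl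
F4 | step 7 | (4S)-1-[2,5-bis(methoxymethoxy)phenyl]-4-[(tert-butyldimethylsilyl)oxy]-3-(chloromethyl)-7-methyloct-6-en-1-yn-3-ol | CC(C)=CC[C@H](O[Si](C)(C)C(C)(C)C)C(O)(CCl)C#Cc1cc(OCOC)ccc1OCOC
F5 | step 11 | 2-(4-{(1S)-1-[(tert-butyldimethylsilyl)oxy]-4-methylpent-3-enyl}furan-2-yl)benzene-1,4-diol | CC(C)=CC[C@H](O[Si](C)(C)C(C)(C)C)c1coc(-c2cc(O)ccc2O)c1
F6 | step 11 | 2-{4-[(1S)-1-hydroxy-4-methylpent-3-enyl]furan-2-yl}benzene-1,4-diol | CC(C)=CC[C@H](O)c1coc(-c2cc(O)ccc2O)c1
F7 | step 11 | 2-{4-[(1S)-4-methyl-1-(3-methylbut-2-enoyloxy)pent-3-enyl]furan-2-yl}-1,4-phenylene bis(3-methylbut-2-enoate) | CC(C)=CC[C@H](OC(=O)C=C(C)C)c1coc(-c2cc(OC(=O)C=C(C)C)ccc2OC(=O)C=C(C)C)c1
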